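## The problem

The target 26 is a labdane of the enantiomeric (ent) series: a trans-fused decalin (ring A = C1–C5 and C10, ring B = C5–C10, labdane numbering) with a six-carbon chain on C9 that ends in a malonic half ester at O15. Five of the six stereocentres lie on the decalin (4S,5S,8S,9S,10R) and depend on one another, so a chair-controlled ring closure can set them relative to each other. The sixth, C13 (S), is insulated from the rings by two methylene groups and has to come from a chiral-pool fragment. C4 and C10 are quaternary; C4 carries an axial methyl (C19) syn to the axial C20 methyl and an equatorial CH2OH (C18), so its two one-carbon groups must be told apart. C8 is a tertiary alcohol with equatorial OH and an axial methyl (C17) that is 1,3-diaxial to C20, the less stable arrangement, which must be made under kinetic control. Three hydroxyls (tertiary O8, primary O15, neopentyl primary O18) must be distinguished so that only O15 is acylated. The malonic half ester does not survive base, hydride or strong heating, and the tertiary alcohol does not survive strong acid, so both belong at the end. The enabling feature is the pattern around the ring fusion: an axial methyl and an equatorial oxygenated carbon on C4, a trans C5/C10 fusion, an equatorial C9 substituent and an oxidised C8. A chair–chair cyclisation of an E-configured, C18-oxygenated 3,4-epoxide through an E C5=C10 alkene onto a C8=C9 allylsilane leaves exactly this pattern. Because the rings belong to the ent series, the abundant labdanes of the normal series are of no use as starting materials.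

## Retrosynthesis

**Ester and last protecting group (26 ⇒ 25 ⇒ 23 + 24).** The O18–Si bond and the O15–acyl bond are cut last. O15 and O18 are both primary, so O18 stays silylated (25) until the ester is in place. The acyl group comes from opening Meldrum's acid 24 with diol 23, which gives the half ester directly, without base or coupling reagent, and leaves the hindered tertiary O8 alone. A protected malonate would need an extra unmasking step. The forward steps must only be mild: neutral heating, then buffered fluoride.

**C8 carbinol and O15 unmasking (23 ⇒ 22 ⇒ 21 ⇒ 20).** The C8–O bond is traced to the C8=C17 methylene of 20 through spiro-epoxide 21. Hydride opening at C17 then gives the equatorial alcohol and axial methyl of 22. A peracid must approach C8 from the face away from the axial C20 methyl, which is the face required. A one-step Mukaiyama hydration (Co(acac)2, PhSiH3, O2) was set aside because a small O2 molecule trapping a planar C8 radical should obey this bias less dependably. A methyl nucleophile added to a C8 carbonyl would enter from the open face and give the wrong epimer. O15 is carried as a benzyl ether, since hydride is used in steps 8, 11 and 18 and an ester would not survive; it is removed by hydrogenolysis (22 ⇒ 23) once no alkene is left.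

**C3 oxygen (20 ⇒ 19 ⇒ 18).** The C3 hydroxyl of 18 is the cost of an epoxide initiator. It is removed by Barton–McCombie reduction of thionocarbonate 19. The thionocarbonate is made under neutral conditions, because an alkoxide at O3 sits 1,3 to the O18 silyl ether and could take the silyl group.

**Key disconnection (18 ⇒ 17).** C4–C5 and C9–C10 are cut together, which opens both rings to the acyclic epoxy diene allylsilane 17. This removes four ring stereocentres and both rings at once. What remains is one epoxide of defined configuration, two alkene geometries and the remote C13. The forward reaction must ionise only the epoxide, close two six-membered rings through chairs, and end with the alkene at C8=C17; the silicon ensures the last point.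

**Epoxide (17 ⇒ 16 ⇒ 15).** The epoxide is traced to the E allylic alcohol 15, whose free hydroxyl lets the Sharpless reagent select this alkene among three and set both epoxide carbons. It is introduced late because the organolithium and hydride steps of the fragment union would endanger it. The silyl ether 17 is made only after epoxidation, so O18 needs no earlier protection.

**C6–C7 bond (15 ⇒ 14 ⇒ 4 + 13).** Cutting C6–C7 gives two fragments of similar size: hydroxy sulfone 4 (C1–C6, C10, C18–C20) as nucleophile and allylic bromide 13 (C7–C9, C11–C17) as electrophile. Sulfone alkylation followed by palladium-catalysed desulfonylation joins two allylic carbons without moving either alkene. The forward step must alkylate carbon, not oxygen, of the dianion of 4.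

**Allylsilane fragment (13 ⇒ 12 ⇒ 11 ⇒ 10 ⇒ 9 ⇒ 8).** The trisubstituted alkene of 13 must have the chain (C11) cis to CH2SiMe3 and trans to C7, or C9 will be epimeric after cyclisation. Allylic oxidation of a citronellol-derived alkene would functionalise the wrong methyl group for this purpose. The alkene is therefore built from aldehyde 8: a Wittig reaction to Z iodo enoate 9 fixes the geometry, a Negishi coupling replaces iodine by CH2SiMe3 with retention (10), and the ester carbon becomes C7 by reduction (11) and bromination (13 via 12).

**Chiral pool (8 ⇒ 7 ⇒ 6 ⇒ 5; 4 ⇒ 3 ⇒ 2 ⇒ 1).** Aldehyde 8 comes from (S)-citronellol 5 by benzylation (6) and ozonolysis (via 7); this supplies C13 with the correct configuration and the C15 oxygen. Sulfone 4 comes from geraniol 1 through bromide 2 and sulfone 3, with SeO2 oxidation of the E methyl group providing C18 in the geometry that the cyclisation turns into the equatorial position.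

## Roads not taken

**Alternative 1: one-carbon ring expansion of a hydrindanol.**
- Cut: C9–C10, taking ring B back to the five-membered ring of vinyl carbinol A1.
- Key step: NBS forms a bromonium ion on the vinyl group; the C10–C8 ring bond migrates to C9, giving the six-membered 8-ketone A2 with a bromomethyl group (C11) on C9.
- Merits: the migrating quaternary C10 keeps its configuration; C9 lies next to the ketone and can equilibrate to the equatorial epimer; no C3 oxygen has to be removed; no electron-poor epoxide has to ionise. In these respects it is safer than the chosen plan.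
- Weak points: the step does not address the hard part of the target. A1 must already hold C4, C5 and C10 in a trans-fused hydrindane, which needs its own multi-step stereocontrolled synthesis. A2 is a β-bromo ketone and loses HBr easily, so attaching C12–C16 (with C13) through C11 is awkward. A methyl nucleophile at the C8 carbonyl would enter from the face away from C20 and give the C8 epimer, so a methylenation followed by the sequence of steps 17 and 18 would still be needed.
- Comparison: the chosen plan offers two rings and four stereocentres in one step from two chiral-pool fragments, at the cost of a riskier initiation and a two-step deoxygenation.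

**Alternative 2: hydroxyl-directed C–H silylation of a C4 gem-dimethyl group.**
- Cut: the C18–O bond is traced to a C18–H bond of the 3-hydroxy gem-dimethyl labdane A3.
- Key step: the 3-hydroxyl is silylated with Et2SiH2, and [Ir(cod)OMe]2 with a phenanthroline ligand inserts into a C–H bond of the equatorial methyl, closing oxasilolane A4. A Tamao–Fleming oxidation would then free the C18 hydroxyl.
- Merits: the cyclisation leading to A3 would use an ordinary gem-dimethyl epoxide, the best-behaved initiator, so the weakest point of the chosen plan disappears. The C3 hydroxyl is also used as a directing group before it is deleted.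
- Weak points: the equatorial 3-hydroxyl is gauche to both methyl groups, so the C18/C19 choice rests on the geometry of the metallacycle alone. After oxidation a secondary and a primary hydroxyl must be differentiated before C3 is deoxygenated. This costs at least three steps more than the chosen endgame and a precious-metal step. A3 belongs to the ent series, so it cannot be taken from natural sources and still needs the same polyene cyclisation.
- Comparison: this is the chosen bond construction with a safer cyclisation and a longer endgame. The chosen plan has the C18 oxygen in place from the start and C4 fixed by alkene geometry at no extra step.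

**Alternative 3: intramolecular Diels–Alder reaction of a tiglate triene.**
- Cut: C3–C4 and C5–C10, giving the acyclic triene A5 with C8, C9 and C13 already in the tether.
- Key step: with Et2AlCl and heat, the E enoate C4=C5 adds across the diene C10=C1–C2=C3 to give decalin A6.
- Merits: two rings and C4, C5 and C10 are made at once, with C4 set by enoate geometry. No C3 oxygen arises; the C1=C2 alkene would go in the same hydrogenation as the benzyl group. C8 is oxygenated before ring formation, so steps 17 and 18 would be unnecessary. No acid-sensitive allylsilane is needed. On these points it is as good as or better than the chosen plan.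
- Weak points: the diene terminus C10 is fully substituted, so one substituent must point into the s-cis diene. The dienophile is a trisubstituted α-methyl enoate. Two quaternary carbons form in the cycloaddition. The tether forces the enoate α-carbon onto the more nucleophilic diene terminus. Trans/cis fusion would rest on the existing C8 and C9 centres. A5, with adjacent C8 and C9 stereocentres beside a diene, is itself a demanding target.
- Comparison: the chosen plan has a precursor with no acyclic stereocentre to build other than C13, and uses a reactivity pattern that matches the substitution of the target.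

Key step: step 14

Remark (assumption): locants and CIP descriptors in the names from 14 onwards follow labdane numbering of 26. Compound 14 is carried as a mixture of C6 epimers and 7 as a mixture at the ozonide carbon, since both centres are removed in the following operation.

## Route

Step 1
Reactants: 1 geraniol
Product: 2 geranyl bromide
Conditions: PBr3, Et2O, −10 °C
Reagents that add atoms: phosphorus tribromide, BrP(Br)Br
Why: Bromination of a primary allylic alcohol by PBr3 (SN2 on the phosphite ester); at low temperature no allylic transposition occurs and the E alkene is kept.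

Step 2
Reactants: 2 geranyl bromide
Product: 3 geranyl phenyl sulfone
Conditions: PhSO2Na, DMF, rt
Reagents that add atoms: sodium benzenesulfinate, [Na+].[O-]S(=O)c1ccccc1
Why: S-Alkylation of the sulfinate by the allylic bromide (SN2) gives the allylic sulfone, which makes C6 a carbon acid for the fragment union.

Step 3
Reactants: 3 geranyl phenyl sulfone
Product: 4 (2E,6E)-2,6-dimethyl-8-(phenylsulfonyl)octa-2,6-dien-1-ol
Conditions: SeO2 (cat.), t-BuOOH, salicylic acid (cat.), CH2Cl2, rt
Reagents that add atoms: selenium dioxide, O=[Se]=O (oxygen donor, regenerated by tert-butyl hydroperoxide, CC(C)(C)OO)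
Why: SeO2 allylic oxidation (ene reaction, then 2,3-sigmatropic shift) attacks the electron-rich terminal alkene at the methyl group trans to the chain, so the new CH2OH (C18) is E to C2; the alkene next to the sulfonyl-bearing carbon is deactivated. The reaction is stopped before over-oxidation to the enal becomes important.

Step 4
Reactants: 5 (S)-citronellol
Product: 6 benzyl (S)-citronellyl ether
Conditions: NaH, BnBr, Bu4NI (cat.), THF, 0 °C to rt
Reagents that add atoms: benzyl bromide, BrCc1ccccc1
Why: Williamson ether synthesis; the benzyl ether survives ozone at low temperature, hydride, organolithium and Lewis acid, and is removed late by hydrogenolysis.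

Step 5
Reactants: 6 benzyl (S)-citronellyl ether
Product: 8 (4S)-6-(benzyloxy)-4-methylhexanal, via secondary ozonide 7 (not isolated)
Conditions: O3, CH2Cl2, −78 °C; then Me2S, −78 °C to rt
Reagents that add atoms: ozone, [O-][O+]=O
Why: Ozonolysis with reductive work-up cuts the trisubstituted alkene to the aldehyde carbon that becomes C9; C13 is three carbons from the carbonyl and cannot epimerise.

Step 6
Reactants: 8 (4S)-6-(benzyloxy)-4-methylhexanal
Product: 9 ethyl (2Z,6S)-8-(benzyloxy)-2-iodo-6-methyloct-2-enoate
Conditions: Ph3P=CHCO2Et, NIS, CH2Cl2, −20 °C; then 8, −20 °C to rt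
Reagents that add atoms: ethyl (triphenylphosphoranylidene)acetate, CCOC(=O)C=P(c1ccccc1)(c1ccccc1)c1ccccc1; N-iodosuccinimide, O=C1CCC(=O)N1I
Why: Wittig reaction of the iodo ylide formed in the flask from the stabilised ylide and NIS; as with other ester-stabilised ylides the chain should end trans to the ester and so cis to iodine (Z), the geometry that later places C11 equatorial.

Step 7
Reactants: 9 ethyl (2Z,6S)-8-(benzyloxy)-2-iodo-6-methyloct-2-enoate
Product: 10 ethyl (2Z,6S)-8-(benzyloxy)-6-methyl-2-[(trimethylsilyl)methyl]oct-2-enoate
Conditions: Me3SiCH2MgCl, ZnCl2, THF, 0 °C; then 9, Pd(PPh3)4 (cat.), rt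
Reagents that add atoms: (trimethylsilyl)methylmagnesium chloride, C[Si](C)(C)C[Mg]Cl
Why: Negishi coupling of the alkenyl iodide with the zinc reagent made in the flask proceeds with retention of alkene geometry and tolerates the ester; it installs C17 with its silicon cis to the chain.

Step 8
Reactants: 10 ethyl (2Z,6S)-8-(benzyloxy)-6-methyl-2-[(trimethylsilyl)methyl]oct-2-enoate
Product: 11 (2Z,6S)-8-(benzyloxy)-6-methyl-2-[(trimethylsilyl)methyl]oct-2-en-1-ol
Conditions: i-Bu2AlH, CH2Cl2, −78 °C
Reagents that add atoms: none
Why: 1,2-Reduction of the conjugated ester to the allylic alcohol at low temperature; the ester carbon becomes C7.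

Step 9
Reactants: 11 (2Z,6S)-8-(benzyloxy)-6-methyl-2-[(trimethylsilyl)methyl]oct-2-en-1-ol
Product: 13 [(2E,6S)-8-(benzyloxy)-2-(bromomethyl)-6-methyloct-2-en-1-yl]trimethylsilane, via allylic mesylate 12 (not isolated)
Conditions: MsCl, Et3N, CH2Cl2, −40 °C; then LiBr, THF, 0 °C
Reagents that add atoms: lithium bromide, [Li+].[Br-]; methanesulfonyl chloride, CS(=O)(=O)Cl (atoms kept only in 12)
Why: Mesylation and SN2 displacement by bromide in one flask give the primary allylic bromide without acid, so the allylsilane is not protodesilylated and the alkene does not move.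

Step 10
Reactants: 4 (2E,6E)-2,6-dimethyl-8-(phenylsulfonyl)octa-2,6-dien-1-ol; 13 [(2E,6S)-8-(benzyloxy)-2-(bromomethyl)-6-methyloct-2-en-1-yl]trimethylsilane
Product: 14 (2E,6E,10Z,14S)-16-(benzyloxy)-2,6,14-trimethyl-8-(phenylsulfonyl)-10-[(trimethylsilyl)methyl]hexadeca-2,6,10-trien-1-ol
Conditions: 4, n-BuLi (2 equiv), THF–DMPU, −78 °C; then 13, −78 to −40 °C
Reagents that add atoms: none
Why: Alkylation of an α-sulfonyl carbanion: two equivalents of base give the alkoxide/carbanion dianion, and the far more nucleophilic carbanion attacks the primary allylic bromide at its α-carbon (SN2), forming C6–C7. The new C6 centre forms as a mixture that is erased in step 11.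

Step 11
Reactants: 14 (2E,6E,10Z,14S)-16-(benzyloxy)-2,6,14-trimethyl-8-(phenylsulfonyl)-10-[(trimethylsilyl)methyl]hexadeca-2,6,10-trien-1-ol
Product: 15 (2E,6E,10Z,14S)-16-(benzyloxy)-2,6,14-trimethyl-10-[(trimethylsilyl)methyl]hexadeca-2,6,10-trien-1-ol
Conditions: Pd(dppp)Cl2 (cat.), LiEt3BH, THF, 0 °C
Reagents that add atoms: none
Why: Palladium-catalysed reductive desulfonylation: the allylic sulfone ionises to a π-allyl complex and hydride is delivered to the less substituted terminus C6, so the C5=C10 alkene stays in place and E. The free hydroxyl only consumes hydride.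

Step 12
Reactants: 15 (2E,6E,10Z,14S)-16-(benzyloxy)-2,6,14-trimethyl-10-[(trimethylsilyl)methyl]hexadeca-2,6,10-trien-1-ol
Product: 16 [(2R,3R)-3-{(3E,7Z,11S)-13-(benzyloxy)-3,11-dimethyl-7-[(trimethylsilyl)methyl]trideca-3,7-dien-1-yl}-2-methyloxiran-2-yl]methanol
Conditions: Ti(OiPr)4 (cat.), D-(−)-diethyl tartrate (cat.), t-BuOOH, 4 Å molecular sieves, CH2Cl2, −20 °C
Reagents that add atoms: tert-butyl hydroperoxide, CC(C)(C)OO
Why: Sharpless asymmetric epoxidation: only the allylic alcohol alkene reacts, and with D-(−)-diethyl tartrate the oxygen goes to the face that gives the (2R,3R)-epoxy alcohol, which is 3R,4R in labdane numbering.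

Step 13
Reactants: 16 the (2R,3R)-epoxy alcohol
Product: 17 tert-butyldimethylsilyl ether of 16 (epoxy diene allylsilane, 3R,4R-epoxide)
Conditions: TBSCl, imidazole, CH2Cl2, 0 °C
Reagents that add atoms: tert-butyldimethylsilyl chloride, CC(C)(C)[Si](C)(C)Cl
Why: Silylation of the primary alcohol under mild base, which avoids Payne rearrangement of the epoxy alcohol; the bulky silyl ether is a poor ligand for aluminium in the next step.

Step 14
Reactants: 17 tert-butyldimethylsilyl ether of 16
Product: 18 (3R,4S,5S,9R,10S,13S)-15-(benzyloxy)-18-[(tert-butyldimethylsilyl)oxy]labd-8(17)-en-3-ol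
Conditions: MeAlCl2, CH2Cl2, −78 °C
Reagents that add atoms: none
Why: MeAlCl2 binds the epoxide oxygen and the tertiary C4–O bond lengthens; C5 of the C5=C10 alkene attacks C4 anti to the departing oxygen, the C10 cation is taken by C9 of the allylsilane, and the β-silyl cation at C8 loses Me3Si to leave the C8=C17 methylene. The closest known reaction type is the Lewis acid-promoted cyclisation of epoxy polyenes with an allylsilane terminator. Ring A closes 6-endo at both the epoxide and the alkene and ring B closes 6-endo at the alkene, each through a chair. C3 is carried unchanged from the Sharpless epoxide and its oxygen ends equatorial. C4 is set by inversion at the epoxide carbon: CH2OSi, trans to C2 in the epoxide, becomes equatorial (C18) and the methyl axial (C19). C5 and C10 follow from anti addition across the E C5=C10 alkene, giving the trans fusion with C20 axial; C9 follows from the Z allylsilane, whose C11 is trans to C7 and so ends equatorial. The step needs ionisation of the epoxide alone and cleavage of C4–O, not C3–O, which the tertiary nature of C4 secures, and it needs the product alkene exocyclic, which the silicon secures; C13 takes no part.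

Step 15
Reactants: 18 the 3-hydroxy-8(17)-ene
Product: 19 O-phenyl thionocarbonate of 18
Conditions: PhOC(S)Cl, pyridine, DMAP (cat.), CH2Cl2, rt
Reagents that add atoms: O-phenyl chlorothionoformate, S=C(Cl)Oc1ccccc1
Why: Acylation of the hindered equatorial C3 hydroxyl to the thionocarbonate; neutral conditions are used in place of xanthate formation because an alkoxide at O3 could take the silyl group from O18.

Step 16
Reactants: 19 O-phenyl thionocarbonate of 18
Product: 20 (4S,5S,9R,10S,13S)-15-(benzyloxy)-18-[(tert-butyldimethylsilyl)oxy]labd-8(17)-ene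
Conditions: Bu3SnH, AIBN (cat.), toluene, 90 °C
Reagents that add atoms: none
Why: Barton–McCombie deoxygenation: the stannyl radical adds to sulfur, the C3–O bond fragments to a secondary radical, and this takes hydrogen from Bu3SnH. C3 ceases to be a stereocentre and the remote exocyclic alkene is not involved.

Step 17
Reactants: 20 the 8(17)-ene
Product: 21 (4S,5S,8S,9S,10R,13S)-15-(benzyloxy)-18-[(tert-butyldimethylsilyl)oxy]-8,17-epoxylabdane
Conditions: mCPBA, CH2Cl2, 0 °C
Reagents that add atoms: 3-chloroperoxybenzoic acid, OOC(=O)c1cccc(Cl)c1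
Why: Prilezhaev epoxidation of the only alkene; the peracid should approach C8=C17 from the face away from the axial C20 methyl, placing the epoxide oxygen equatorial on C8 and fixing the C8 configuration.

Step 18
Reactants: 21 the 8,17-epoxide
Product: 22 (4S,5S,8S,9S,10R,13S)-15-(benzyloxy)-18-[(tert-butyldimethylsilyl)oxy]labdan-8-ol
Conditions: LiAlH4, THF, 0 °C to reflux
Reagents that add atoms: none
Why: Hydride opening of the spiro epoxide by SN2 attack at the unhindered CH2 (C17); the C8–O bond is untouched, so the equatorial tertiary alcohol and axial C17 methyl of the target result.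

Step 19
Reactants: 22 the 8-ol benzyl ether
Product: 23 (4S,5S,8S,9S,10R,13S)-18-[(tert-butyldimethylsilyl)oxy]labdane-8,15-diol
Conditions: H2 (1 atm), Pd/C, EtOAc, rt
Reagents that add atoms: none
Why: Hydrogenolysis of the benzyl ether; no alkene is left, and the silyl ether and the tertiary alcohol are inert in ethyl acetate.

Step 20
Reactants: 23 the 8,15-diol; 24 Meldrum's acid
Product: 25 3-{[(4S,5S,8S,9S,10R,13S)-18-[(tert-butyldimethylsilyl)oxy]-8-hydroxylabdan-15-yl]oxy}-3-oxopropanoic acid
Conditions: toluene, 90 °C
Reagents that add atoms: none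
Why: Acylation by ring opening of Meldrum's acid: the primary alcohol adds to a carbonyl of 24 and acetone is lost, giving the malonic half ester directly without base. The tertiary C8 hydroxyl is too hindered to compete and O18 is still silylated.

Step 21
Reactants: 25 the silylated half ester
Product: 26 (4S,5S,8S,9S,10R,13S)-8,18-dihydroxylabdan-15-yl hydrogen malonate (CNP0324566.1)
Conditions: HF·pyridine, pyridine, THF, 0 °C to rt
Reagents that add atoms: none
Why: Fluoride cleavage of the silyl ether under buffered conditions that should neither cleave the malonate ester nor dehydrate the tertiary alcohol.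

## Compound list

1 | geraniol, (2E)-3,7-dimethylocta-2,6-dien-1-ol | CC(C)=CCC/C(C)=C/CO | starting material
2 | geranyl bromide, (2E)-1-bromo-3,7-dimethylocta-2,6-diene | CC(C)=CCC/C(C)=C/CBr | intermediate
3 | geranyl phenyl sulfone, {[(2E)-3,7-dimethylocta-2,6-dien-1-yl]sulfonyl}benzene | CC(C)=CCC/C(C)=C/CS(=O)(=O)c1ccccc1 | intermediate
4 | (2E,6E)-2,6-dimethyl-8-(phenylsulfonyl)octa-2,6-dien-1-ol | OC/C(C)=C/CC/C(C)=C/CS(=O)(=O)c1ccccc1 | intermediate
5 | (S)-citronellol, (3S)-3,7-dimethyloct-6-en-1-ol | C[C@H](CCO)CCC=C(C)C | starting material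
6 | benzyl (S)-citronellyl ether, (3S)-1-(benzyloxy)-3,7-dimethyloct-6-ene | C[C@H](CCOCc1ccccc1)CCC=C(C)C | intermediate
7 | secondary ozonide of 6, 3-[(3S)-5-(benzyloxy)-3-methylpentyl]-5,5-dimethyl-1,2,4-trioxolane (mixture at the ring carbon) | C[C@H](CCOCc1ccccc1)CCC2OOC(C)(C)O2 | intermediate
8 | (4S)-6-(benzyloxy)-4-methylhexanal | C[C@H](CCOCc1ccccc1)CCC=O | intermediate
9 | ethyl (2Z,6S)-8-(benzyloxy)-2-iodo-6-methyloct-2-enoate | C[C@H](CCOCc1ccccc1)CC/C=C(\I)C(=O)OCC | intermediate
10 | ethyl (2Z,6S)-8-(benzyloxy)-6-methyl-2-[(trimethylsilyl)methyl]oct-2-enoate | C[C@H](CCOCc1ccccc1)CC/C=C(\C[Si](C)(C)C)C(=O)OCC | intermediate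
11 | (2Z,6S)-8-(benzyloxy)-6-methyl-2-[(trimethylsilyl)methyl]oct-2-en-1-ol | C[C@H](CCOCc1ccccc1)CC/C=C(\C[Si](C)(C)C)CO | intermediate
12 | methanesulfonate of 11 | C[C@H](CCOCc1ccccc1)CC/C=C(\C[Si](C)(C)C)COS(C)(=O)=O | intermediate
13 | [(2E,6S)-8-(benzyloxy)-2-(bromomethyl)-6-methyloct-2-en-1-yl]trimethylsilane (chain cis to CH2SiMe3) | C[C@H](CCOCc1ccccc1)CC/C=C(\C[Si](C)(C)C)CBr | intermediate
14 | (2E,6E,10Z,14S)-16-(benzyloxy)-2,6,14-trimethyl-8-(phenylsulfonyl)-10-[(trimethylsilyl)methyl]hexadeca-2,6,10-trien-1-ol (both epimers at the sulfonyl carbon) | C[C@H](CCOCc1ccccc1)CC/C=C(\C[Si](C)(C)C)CC(/C=C(\C)CC/C=C(\C)CO)S(=O)(=O)c1ccccc1 | intermediate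
15 | (2E,6E,10Z,14S)-16-(benzyloxy)-2,6,14-trimethyl-10-[(trimethylsilyl)methyl]hexadeca-2,6,10-trien-1-ol | C[C@H](CCOCc1ccccc1)CC/C=C(\C[Si](C)(C)C)CC/C=C(\C)CC/C=C(\C)CO | intermediate
16 | [(2R,3R)-3-{(3E,7Z,11S)-13-(benzyloxy)-3,11-dimethyl-7-[(trimethylsilyl)methyl]trideca-3,7-dien-1-yl}-2-methyloxiran-2-yl]methanol | C[C@H](CCOCc1ccccc1)CC/C=C(\C[Si](C)(C)C)CC/C=C(\C)CC[C@H]1O[C@]1(C)CO | intermediate
17 | tert-butyldimethylsilyl ether of 16 (3R,4R-epoxide, E C5=C10, Z C8=C9 allylsilane; labdane numbering) | C[C@H](CCOCc1ccccc1)CC/C=C(\C[Si](C)(C)C)CC/C=C(\C)CC[C@H]1O[C@]1(C)CO[Si](C)(C)C(C)(C)C | intermediate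
18 | (3R,4S,5S,9R,10S,13S)-15-(benzyloxy)-18-[(tert-butyldimethylsilyl)oxy]labd-8(17)-en-3-ol (trans-decalin, 3-OH equatorial and cis to the C19 and C20 methyls) | C[C@H](CCOCc1ccccc1)CC[C@H]1[C@]2(C)CC[C@@H](O)[C@](C)(CO[Si](C)(C)C(C)(C)C)[C@H]2CCC1=C | intermediate
19 | O-phenyl thionocarbonate of 18 (at O3) | C[C@H](CCOCc1ccccc1)CC[C@H]1[C@]2(C)CC[C@@H](OC(=S)Oc3ccccc3)[C@](C)(CO[Si](C)(C)C(C)(C)C)[C@H]2CCC1=C | intermediate
20 | (4S,5S,9R,10S,13S)-15-(benzyloxy)-18-[(tert-butyldimethylsilyl)oxy]labd-8(17)-ene | C[C@H](CCOCc1ccccc1)CC[C@H]1[C@]2(C)CCC[C@](C)(CO[Si](C)(C)C(C)(C)C)[C@H]2CCC1=C | intermediate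
21 | (4S,5S,8S,9S,10R,13S)-15-(benzyloxy)-18-[(tert-butyldimethylsilyl)oxy]-8,17-epoxylabdane (epoxide oxygen equatorial, anti to C20) | C[C@H](CCOCc1ccccc1)CC[C@H]1[C@]2(C)CCC[C@](C)(CO[Si](C)(C)C(C)(C)C)[C@H]2CC[C@@]13CO3 | intermediate
22 | (4S,5S,8S,9S,10R,13S)-15-(benzyloxy)-18-[(tert-butyldimethylsilyl)oxy]labdan-8-ol | C[C@H](CCOCc1ccccc1)CC[C@H]1[C@]2(C)CCC[C@](C)(CO[Si](C)(C)C(C)(C)C)[C@H]2CC[C@]1(C)O | intermediate
23 | (4S,5S,8S,9S,10R,13S)-18-[(tert-butyldimethylsilyl)oxy]labdane-8,15-diol | C[C@H](CCO)CC[C@H]1[C@]2(C)CCC[C@](C)(CO[Si](C)(C)C(C)(C)C)[C@H]2CC[C@]1(C)O | intermediate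
24 | Meldrum's acid, 2,2-dimethyl-1,3-dioxane-4,6-dione | CC1(C)OC(=O)CC(=O)O1 | starting material
25 | 3-{[(4S,5S,8S,9S,10R,13S)-18-[(tert-butyldimethylsilyl)oxy]-8-hydroxylabdan-15-yl]oxy}-3-oxopropanoic acid | C[C@H](CCOC(=O)CC(=O)O)CC[C@H]1[C@]2(C)CCC[C@](C)(CO[Si](C)(C)C(C)(C)C)[C@H]2CC[C@]1(C)O | intermediate
26 | (4S,5S,8S,9S,10R,13S)-8,18-dihydroxylabdan-15-yl hydrogen malonate (CNP0324566.1) | C[C@H](CCOC(=O)CC(=O)O)CC[C@H]1[C@]2(C)CCC[C@](C)(CO)[C@H]2CC[C@]1(C)O | target

## Step count and risks

Total: 21 steps. Longest linear sequence: 18 steps (from 5: steps 4–9, then 10–21); the geraniol branch (steps 1–3) joins at step 10.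

**Step 14 (key step).** The CH2OSi group slows ionisation at C4. Once the C4–O bond stretches, a 1,2-hydride shift from C18 to C4 (semipinacol-type collapse toward a C18 aldehyde, assisted by the O18 lone pair) may outrun alkene participation. Loss of a proton from the C10 cation after the first ring may also outrun the second ring closure. The fallback forms the same two bonds by a radical and sets out from 6 and 4:
- 6 is oxidised at its E methyl group (SeO2, t-BuOOH) to (2E,6S)-8-(benzyloxy)-2,6-dimethyloct-2-en-1-ol F1 and converted (CBr4, PPh3) into (2E,6S)-8-(benzyloxy)-1-bromo-2,6-dimethyloct-2-ene F2.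
- The dianion of 4 is alkylated with F2 to the silicon-free hydroxy sulfone F3, which is desulfonylated as in step 11 to the trienol F4.
- Sharpless epoxidation as in step 12 gives the epoxy alcohol F5, and silylation gives its tert-butyldimethylsilyl ether F6.
- Cp2TiCl (trivalent titanium, from Cp2TiCl2 and Mn dust in THF) opens the epoxide of F6 homolytically to the C4 radical. This closes rings A and B by two 6-endo additions, and the C8 radical loses a hydrogen atom from C17. The route is rejoined at 18.

A radical cannot undergo the hydride shift. C4 would then rest on the preference of the larger CH2OSi group for the equatorial site, not on the epoxide geometry, which is why this is the reserve and not the plan.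

**Step 6.** The Z selectivity of the Wittig reaction may erode, since the iodo ylide may discriminate less than the parent ylide; any E isomer would end as the C9 epimer after cyclisation. The fallback fixes the geometry by anti-carbometalation of an alkyne, sets out from 8 and bypasses 9 and 10:
- Ohira–Bestmann homologation (dimethyl (1-diazo-2-oxopropyl)phosphonate, K2CO3, MeOH) gives (3S)-1-(benzyloxy)-3-methylhept-6-yne F7.
- Lithiation (n-BuLi) and addition to paraformaldehyde gives (6S)-8-(benzyloxy)-6-methyloct-2-yn-1-ol F8.
- Copper-catalysed addition of Me3SiCH2MgCl (CuI, Et2O) across the alkyne, directed by the magnesium alkoxide, is anti. It places CH2SiMe3 on C8 trans to the new C9–H, hence cis to the chain, and returns to 11.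

**Step 10.** Alkylation of the dianion may be incomplete or unselective (aggregation of the lithium alkoxide, O-alkylation, proton transfer to the bromide). The fallback protects O18 for the union, sets out from 4 and returns at 15:
- 4 is silylated (TBSCl, imidazole) to its tert-butyldimethylsilyl ether F9.
- The monoanion of F9 (n-BuLi, THF, −78 °C) is alkylated with 13 to the silylated sulfone F10.
- Desulfonylation as in step 11 gives the silyl ether F11.
- Bu4NF buffered with AcOH at 0 °C frees the alcohol 15.

**Step 17.** The peracid may show poor facial selectivity at C8=C17; attack from the C20 face gives the C8 epimer. The fallback uses a bulkier reagent and closes the epoxide afterwards; it sets out from 20 and returns at 21: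
- Dihydroxylation with OsO4 (cat.) and N-methylmorpholine N-oxide gives the 8,17-diol F12.
- Tosylation of the primary hydroxyl (TsCl, pyridine) gives the 17-tosylate F13.
- K2CO3 in MeOH closes F13 to epoxide 21.

## Further compounds

F1 | step 14 | (2E,6S)-8-(benzyloxy)-2,6-dimethyloct-2-en-1-ol | C[C@H](CCOCc1ccccc1)CC/C=C(\C)CO
F2 | step 14 | (2E,6S)-8-(benzyloxy)-1-bromo-2,6-dimethyloct-2-ene | C[C@H](CCOCc1ccccc1)CC/C=C(\C)CBr
F3 | step 14 | (2E,6E,10E,14S)-16-(benzyloxy)-2,6,10,14-tetramethyl-8-(phenylsulfonyl)hexadeca-2,6,10-trien-1-ol | C[C@H](CCOCc1ccccc1)CC/C=C(\C)CC(/C=C(\C)CC/C=C(\C)CO)S(=O)(=O)c1ccccc1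
F4 | step 14 | (2E,6E,10E,14S)-16-(benzyloxy)-2,6,10,14-tetramethylhexadeca-2,6,10-trien-1-ol | C[C@H](CCOCc1ccccc1)CC/C=C(\C)CC/C=C(\C)CC/C=C(\C)CO
F5 | step 14 | [(2R,3R)-3-{(3E,7E,11S)-13-(benzyloxy)-3,7,11-trimethyltrideca-3,7-dien-1-yl}-2-methyloxiran-2-yl]methanol | C[C@H](CCOCc1ccccc1)CC/C=C(\C)CC/C=C(\C)CC[C@H]1O[C@]1(C)CO
F6 | step 14 | tert-butyldimethylsilyl ether of F5 | C[C@H](CCOCc1ccccc1)CC/C=C(\C)CC/C=C(\C)CC[C@H]1O[C@]1(C)CO[Si](C)(C)C(C)(C)C
F7 | step 6 | (3S)-1-(benzyloxy)-3-methylhept-6-yne | C[C@H](CCOCc1ccccc1)CCC#C
F8 | step 6 | (6S)-8-(benzyloxy)-6-methyloct-2-yn-1-ol | C[C@H](CCOCc1ccccc1)CCC#CCO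
F9 | step 10 | tert-butyl{[(2E,6E)-2,6-dimethyl-8-(phenylsulfonyl)octa-2,6-dien-1-yl]oxy}dimethylsilane | CC(C)(C)[Si](C)(C)OC/C(C)=C/CC/C(C)=C/CS(=O)(=O)c1ccccc1
F10 | step 10 | tert-butyldimethylsilyl ether of 14 | C[C@H](CCOCc1ccccc1)CC/C=C(\C[Si](C)(C)C)CC(/C=C(\C)CC/C=C(\C)CO[Si](C)(C)C(C)(C)C)S(=O)(=O)c1ccccc1
F11 | step 10 | tert-butyldimethylsilyl ether of 15 | C[C@H](CCOCc1ccccc1)CC/C=C(\C[Si](C)(C)C)CC/C=C(\C)CC/C=C(\C)CO[Si](C)(C)C(C)(C)C
F12 | step 17 | (4S,5S,8S,9S,10R,13S)-15-(benzyloxy)-18-[(tert-butyldimethylsilyl)oxy]labdane-8,17-diol | C[C@H](CCOCc1ccccc1)CC[C@H]1[C@]2(C)CCC[C@](C)(CO[Si](C)(C)C(C)(C)C)[C@H]2CC[C@]1(CO)O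
F13 | step 17 | 17-(4-methylbenzenesulfonate) of F12 | C[C@H](CCOCc1ccccc1)CC[C@H]1[C@]2(C)CCC[C@](C)(CO[Si](C)(C)C(C)(C)C)[C@H]2CC[C@]1(COS(=O)(=O)c3ccc(C)cc3)O
A1 | alternative 1 | trans-fused 1-vinylhydrindan-1-ol carrying the C4 quaternary centre (C8 epimer immaterial) | C=CC1(O)CC[C@@H]2[C@@](C)(CO[Si](C)(C)C(C)(C)C)CCC[C@@]12C
A2 | alternative 1 | trans-decalin 8-ketone with bromomethyl group (C11) on C9 | BrC[C@H]1[C@]2(C)CCC[C@](C)(CO[Si](C)(C)C(C)(C)C)[C@H]2CCC1=O
A3 | alternative 2 | 3-hydroxy-4,4-dimethyl labdane, O15 pivalate, O8 triethylsilyl ether | C[C@H](CCOC(=O)C(C)(C)C)CC[C@H]1[C@]2(C)CC[C@@H](O)C(C)(C)[C@H]2CC[C@]1(C)O[Si](CC)(CC)CC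
A4 | alternative 2 | C3–O–Si–C18 oxasilolane | C[C@H](CCOC(=O)C(C)(C)C)CC[C@H]1[C@]2(C)CC[C@H]3O[Si](CC)(CC)C[C@]3(C)[C@H]2CC[C@]1(C)O[Si](CC)(CC)CC
A5 | alternative 3 | acyclic tiglate triene with C8, C9 and C13 in the tether | C=C/C=C(\C)[C@H](CC[C@H](C)CCOCc1ccccc1)[C@@](C)(O[Si](CC)(CC)CC)CC/C=C(\C)C(=O)OCC
A6 | alternative 3 | trans-decalin C18 ethyl ester with C1=C2 alkene | C[C@H](CCOCc1ccccc1)CC[C@H]1[C@]2(C)C=CC[C@](C)(C(=O)OCC)[C@H]2CC[C@]1(C)O[Si](CC)(CC)CC
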